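**Strategy.** The pyran ring is disconnected at C2–C3 and O1–C8a, so that a one-carbon, one-oxygen unit (C2–O1, from ethyl formate) is stitched between C3 and ring A. The precursor is a deoxybenzoin: a temporary C4 ketone makes C3 (between the carbonyl and ring B) nucleophilic and makes C8a, which carries fluoride ortho to that carbonyl, electrophilic. In one operation, C-formylation at C3 and displacement of fluoride at C8a by the formyl-derived enolate oxygen close the ring as an isoflavone. Asymmetric transfer hydrogenation with dynamic kinetic resolution then sets C3 as S, and one hydrogenolysis removes the C4 oxygen and both benzyl groups.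

Key step: step 8

Assumption: 2,6-dimethoxyphenol and 3-fluoro-2-methoxyphenol are taken as purchasable; atoms are numbered as in a chroman (O1, C2, C3, C4, C4a, C5 to C8, C8a; ring B primed).

**Ring B fragment**

Step 1
Reactants: 1 2,6-dimethoxyphenol
Product: 2 2-(benzyloxy)-1,3-dimethoxybenzene
Conditions: BnBr, K2CO3, DMF, 60 °C
Reagents that add atoms: benzyl bromide, BrCc1ccccc1
Why: Williamson O-benzylation of the phenol, which also masks the central oxygen so that the two methoxy groups direct the next step.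

Step 2
Reactants: 2 2-(benzyloxy)-1,3-dimethoxybenzene
Product: 3 3-(benzyloxy)-1,5-dibromo-2,4-dimethoxybenzene
Conditions: NBS (2.1 equiv), MeCN, 0 °C to rt
Reagents that add atoms: N-bromosuccinimide, O=C1CCC(=O)N1Br
Why: Electrophilic aromatic bromination should occur twice at the two equivalent positions ortho and para to the methoxy groups, as in 1,2,3-trialkoxybenzenes, and spare the position para to the twisted benzyloxy group.

Step 3
Reactants: 3 3-(benzyloxy)-1,5-dibromo-2,4-dimethoxybenzene
Product: 6 3-(benzyloxy)-5-bromo-2,4-dimethoxyphenol, via aryllithium 4 (not isolated), via dimethyl arylboronate 5 (not isolated)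
Conditions: n-BuLi (1.0 equiv), THF, −78 °C; B(OMe)3, −78 °C to rt; then AcOH, 30% aq. H2O2, 0 °C to rt
Reagents that add atoms: hydrogen peroxide, OO (trimethyl borate, COB(OC)OC, leaves atoms only in intermediate 5)
Why: Single bromine–lithium exchange on the symmetric dibromide, borylation and boronate oxidation (1,2-aryl shift from boron to oxygen) turn one C–Br into C–OH, and the symmetry makes the choice of bromine irrelevant.

Step 4
Reactants: 6 3-(benzyloxy)-5-bromo-2,4-dimethoxyphenol
Product: 7 3-(benzyloxy)-1-bromo-2,4,5-trimethoxybenzene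
Conditions: MeI, K2CO3, acetone, reflux
Reagents that add atoms: iodomethane, CI
Why: Williamson O-methylation of the phenol completes the oxygen pattern of ring B with only O3' differentiated as a benzyl ether.

**Ring A fragment**

Step 5
Reactants: 8 3-fluoro-2-methoxyphenol
Product: 9 1-(benzyloxy)-3-fluoro-2-methoxybenzene
Conditions: BnBr, K2CO3, DMF, 60 °C
Reagents that add atoms: benzyl bromide, BrCc1ccccc1
Why: Williamson O-benzylation protects the future 7-hydroxyl as a group that the last step removes.

Step 6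
Reactants: 9 1-(benzyloxy)-3-fluoro-2-methoxybenzene
Product: 10 1-[4-(benzyloxy)-2-fluoro-3-methoxyphenyl]ethan-1-one
Conditions: Ac2O, Sc(OTf)3 (10 mol %), MeNO2, 50 °C
Reagents that add atoms: acetic anhydride, CC(=O)OC(C)=O
Why: Friedel–Crafts acylation should go para to the benzyloxy group, because the methoxy group flanked by OBn and F is twisted out of conjugation, which places the acetyl group next to fluorine.

**Assembly**

Step 7
Reactants: 10 1-[4-(benzyloxy)-2-fluoro-3-methoxyphenyl]ethan-1-one; 7 3-(benzyloxy)-1-bromo-2,4,5-trimethoxybenzene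
Product: 11 1-[4-(benzyloxy)-2-fluoro-3-methoxyphenyl]-2-[3-(benzyloxy)-2,4,5-trimethoxyphenyl]ethan-1-one
Conditions: Pd(OAc)2 (3 mol %), XPhos, K3PO4, toluene, 90 °C
Reagents that add atoms: none
Why: Palladium-catalysed α-arylation of the methyl ketone enolate with the aryl bromide should give the deoxybenzoin; the C–F bond is inert to the catalyst, the mild base limits attack on fluoride, and the ortho-methoxy group of 7 disfavours a second arylation.

Step 8
Reactants: 11 1-[4-(benzyloxy)-2-fluoro-3-methoxyphenyl]-2-[3-(benzyloxy)-2,4,5-trimethoxyphenyl]ethan-1-one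
Product: 13 7-(benzyloxy)-3-[3-(benzyloxy)-2,4,5-trimethoxyphenyl]-8-methoxy-4H-chromen-4-one, via sodium enolate of the α-formyl ketone 12 (not isolated)
Conditions: HCO2Et, NaH, THF, 0 °C to rt; then evaporate, DMF, 110 °C
Reagents that add atoms: ethyl formate, CCOC=O
Why: NaH converts the C3 methylene of 11 (acidified by the C4 ketone and ring B) into its enolate, which undergoes a crossed Claisen C-formylation with ethyl formate to form C2–C3 and rests as the chelated sodium enolate 12, in which the former formyl oxygen is the future O1. On heating in DMF this oxygen attacks C8a, whose fluoride lies ortho to the C4 carbonyl, in an intramolecular addition–elimination (SNAr) through a Meisenheimer adduct stabilised by that carbonyl, and loss of fluoride gives the pyranone ring of 13. The closest known reaction types are the formate-based isoflavone synthesis from deoxybenzoins and the closure of chromones, xanthones and 4-quinolones by displacement of an ortho-fluoride by a 1,3-dicarbonyl enolate oxygen or an ortho-acyl phenoxide. The single ring closes in a 6-exo-trig mode at C8a, with the oxygen cis to the aroyl group on the enolate double bond, a geometry reached by enolate equilibration. No stereocentre is created because C3 becomes sp2; it is set in step 9. The step needs C- over O-formylation (secured by the reversibility of O-formylation and the stability of 12), a single formylation (12 has no C3–H left) and ring closure over attack of ethoxide at C8a (secured by removing ethanol and excess formate before heating and by the six-membered transition state).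

Step 9
Reactants: 13 7-(benzyloxy)-3-[3-(benzyloxy)-2,4,5-trimethoxyphenyl]-8-methoxy-4H-chromen-4-one
Product: 15 (3S,4S)-7-(benzyloxy)-3-[3-(benzyloxy)-2,4,5-trimethoxyphenyl]-8-methoxychroman-4-ol, via isoflavanone 14 (not isolated)
Conditions: RuCl[(S,S)-TsDPEN](p-cymene) (5 mol %), HCO2H/Et3N (5:2), EtOAc, 45 °C
Reagents that add atoms: none
Why: Noyori–Ikariya asymmetric transfer hydrogenation should first reduce the C2=C3 bond to isoflavanone 14, whose C3 epimerises under Et3N, and then reduce the C4 ketone under dynamic kinetic resolution, the (S,S) catalyst setting C4 as S (as in the S-carbinols it gives from aryl alkyl ketones) and hydride delivery anti to the 3-aryl group setting C3 as S in the cis alcohol.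

Step 10
Reactants: 15 (3S,4S)-7-(benzyloxy)-3-[3-(benzyloxy)-2,4,5-trimethoxyphenyl]-8-methoxychroman-4-ol
Product: 16 (3S)-3-(3-hydroxy-2,4,5-trimethoxyphenyl)-8-methoxychroman-7-ol (CNP0201239.1)
Conditions: H2 (3 atm), 10% Pd/C, EtOH/AcOH (10:1), rt
Reagents that add atoms: none
Why: Palladium-catalysed hydrogenolysis should cleave both benzyl ethers and the benzylic C4–O bond (activated by the para oxygen at C7) without touching C3, so the S configuration is carried into the isoflavan.

**Compound list**

1 | 2,6-dimethoxyphenol | COc1cccc(OC)c1O | starting material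
2 | 2-(benzyloxy)-1,3-dimethoxybenzene | COc1cccc(OC)c1OCc1ccccc1 | intermediate
3 | 3-(benzyloxy)-1,5-dibromo-2,4-dimethoxybenzene | COc1c(Br)cc(Br)c(OC)c1OCc1ccccc1 | intermediate
4 | [3-(benzyloxy)-5-bromo-2,4-dimethoxyphenyl]lithium (not isolated) | [Li]c1cc(Br)c(OC)c(OCc2ccccc2)c1OC | intermediate
5 | dimethyl [3-(benzyloxy)-5-bromo-2,4-dimethoxyphenyl]boronate (not isolated) | COB(OC)c1cc(Br)c(OC)c(OCc2ccccc2)c1OC | intermediate
6 | 3-(benzyloxy)-5-bromo-2,4-dimethoxyphenol | Oc1cc(Br)c(OC)c(OCc2ccccc2)c1OC | intermediate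
7 | 3-(benzyloxy)-1-bromo-2,4,5-trimethoxybenzene | COc1cc(Br)c(OC)c(OCc2ccccc2)c1OC | intermediate
8 | 3-fluoro-2-methoxyphenol | COc1c(O)cccc1F | starting material
9 | 1-(benzyloxy)-3-fluoro-2-methoxybenzene | COc1c(OCc2ccccc2)cccc1F | intermediate
10 | 1-[4-(benzyloxy)-2-fluoro-3-methoxyphenyl]ethan-1-one | CC(=O)c1ccc(OCc2ccccc2)c(OC)c1F | intermediate
11 | 1-[4-(benzyloxy)-2-fluoro-3-methoxyphenyl]-2-[3-(benzyloxy)-2,4,5-trimethoxyphenyl]ethan-1-one | COc1cc(CC(=O)c2ccc(OCc3ccccc3)c(OC)c2F)c(OC)c(OCc2ccccc2)c1OC | intermediate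
12 | sodium 2-[3-(benzyloxy)-2,4,5-trimethoxyphenyl]-3-[4-(benzyloxy)-2-fluoro-3-methoxyphenyl]-3-oxoprop-1-en-1-olate (not isolated) | COc1cc(C(=C[O-])C(=O)c2ccc(OCc3ccccc3)c(OC)c2F)c(OC)c(OCc2ccccc2)c1OC.[Na+] | intermediate
13 | 7-(benzyloxy)-3-[3-(benzyloxy)-2,4,5-trimethoxyphenyl]-8-methoxy-4H-chromen-4-one | COc1cc(-c2coc3c(ccc(OCc4ccccc4)c3OC)c2=O)c(OC)c(OCc2ccccc2)c1OC | intermediate
14 | 7-(benzyloxy)-3-[3-(benzyloxy)-2,4,5-trimethoxyphenyl]-8-methoxychroman-4-one (C3 epimerising, not isolated) | COc1cc(C2COc3c(ccc(OCc4ccccc4)c3OC)C2=O)c(OC)c(OCc2ccccc2)c1OC | intermediate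
15 | (3S,4S)-7-(benzyloxy)-3-[3-(benzyloxy)-2,4,5-trimethoxyphenyl]-8-methoxychroman-4-ol (cis) | COc1cc([C@H]2COc3c(ccc(OCc4ccccc4)c3OC)[C@H]2O)c(OC)c(OCc2ccccc2)c1OC | intermediate
16 | (3S)-3-(3-hydroxy-2,4,5-trimethoxyphenyl)-8-methoxychroman-7-ol | COc1cc([C@H]2COc3c(ccc(O)c3OC)C2)c(OC)c(O)c1OC | target

**Step count.** Total: 10 steps. Longest linear sequence: 8 steps (steps 1, 2, 3, 4, 7, 8, 9, 10).

**Steps most likely to fail**

Step 8. The displacement of fluoride on the electron-rich ring A, whose ketone is tied up in the enolate, may be slow, so that deformylation or attack of ethoxide at C8a competes. The fallback places the ring oxygen on ring A first and uses the known iodochromone–Suzuki isoflavone synthesis. It sets out from bromide 7 and purchasable 2-methoxyresorcinol (COc1c(O)cccc1O) and returns at 13. 2-Methoxyresorcinol is C-acetylated (AcOH, BF3·OEt2, 90 °C) to 1-(2,4-dihydroxy-3-methoxyphenyl)ethan-1-one F1. The non-chelated 4-hydroxyl is benzylated (BnBr, K2CO3, acetone) to 1-[4-(benzyloxy)-2-hydroxy-3-methoxyphenyl]ethan-1-one F2. Condensation with DMF dimethyl acetal gives (E)-1-[4-(benzyloxy)-2-hydroxy-3-methoxyphenyl]-3-(dimethylamino)prop-2-en-1-one F3, and I2 in CHCl3 closes it to 7-(benzyloxy)-3-iodo-8-methoxy-4H-chromen-4-one F4. In parallel 7 is borylated (B2pin2, Pd(dppf)Cl2, KOAc, dioxane, 90 °C) to 2-[3-(benzyloxy)-2,4,5-trimethoxyphenyl]-4,4,5,5-tetramethyl-1,3,2-dioxaborolane F5. Suzuki coupling of F4 with F5 (Pd(PPh3)4, Na2CO3, DME/H2O, 80 °C) should give 13.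

Step 10. Acid-assisted loss of water from C4 to the isoflav-3-ene (or a quinone methide that tautomerises to it) before C–O hydrogenolysis would erode the C3 configuration, and cleavage of the C4–O bond may also stop short. The fallback removes the C4 oxygen by a radical path that cannot touch C3. It sets out from 15 and returns at 16. 15 is acylated (PhOC(=S)Cl, pyridine, CH2Cl2) to O-[(3S,4S)-7-(benzyloxy)-3-[3-(benzyloxy)-2,4,5-trimethoxyphenyl]-8-methoxychroman-4-yl] O-phenyl carbonothioate F6. Barton–McCombie reduction (Bu3SnH, AIBN, toluene, 80 °C) gives (3S)-7-(benzyloxy)-3-[3-(benzyloxy)-2,4,5-trimethoxyphenyl]-8-methoxychromane F7. Neutral hydrogenolysis (H2, Pd/C, EtOAc/EtOH) then frees both phenols to give 16.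

Step 6. Acylation may go ortho to the benzyloxy group, or the Lewis acid may cleave or migrate the benzyl group. The fallback fixes the position by halogenation and cross-coupling. It sets out from 8 and returns at 10. Para-bromination of the phenol (NBS, MeCN, 0 °C) gives 4-bromo-3-fluoro-2-methoxyphenol F8. Benzylation (BnBr, K2CO3, DMF) gives 1-(benzyloxy)-4-bromo-3-fluoro-2-methoxybenzene F9. Stille coupling with tributyl(1-ethoxyvinyl)stannane (Pd(PPh3)4, toluene, 100 °C) gives 1-(benzyloxy)-4-(1-ethoxyvinyl)-3-fluoro-2-methoxybenzene F10, which aqueous HCl hydrolyses to 10.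

Further compounds
F1 | step 8 | 1-(2,4-dihydroxy-3-methoxyphenyl)ethan-1-one | CC(=O)c1ccc(O)c(OC)c1O
F2 | step 8 | 1-[4-(benzyloxy)-2-hydroxy-3-methoxyphenyl]ethan-1-one | CC(=O)c1ccc(OCc2ccccc2)c(OC)c1O
F3 | step 8 | (E)-1-[4-(benzyloxy)-2-hydroxy-3-methoxyphenyl]-3-(dimethylamino)prop-2-en-1-one | CN(C)/C=C/C(=O)c1ccc(OCc2ccccc2)c(OC)c1O
F4 | step 8 | 7-(benzyloxy)-3-iodo-8-methoxy-4H-chromen-4-one | O=c1c(I)coc2c(OC)c(OCc3ccccc3)ccc12
F5 | step 8 | 2-[3-(benzyloxy)-2,4,5-trimethoxyphenyl]-4,4,5,5-tetramethyl-1,3,2-dioxaborolane | COc1cc(B2OC(C)(C)C(C)(C)O2)c(OC)c(OCc2ccccc2)c1OC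
F6 | step 10 | O-[(3S,4S)-7-(benzyloxy)-3-[3-(benzyloxy)-2,4,5-trimethoxyphenyl]-8-methoxychroman-4-yl] O-phenyl carbonothioate | COc1cc([C@H]2COc3c(ccc(OCc4ccccc4)c3OC)[C@H]2OC(=S)Oc2ccccc2)c(OC)c(OCc2ccccc2)c1OC
F7 | step 10 | (3S)-7-(benzyloxy)-3-[3-(benzyloxy)-2,4,5-trimethoxyphenyl]-8-methoxychromane | COc1cc([C@H]2COc3c(ccc(OCc4ccccc4)c3OC)C2)c(OC)c(OCc2ccccc2)c1OC
F8 | step 6 | 4-bromo-3-fluoro-2-methoxyphenol | COc1c(O)ccc(Br)c1F
F9 | step 6 | 1-(benzyloxy)-4-bromo-3-fluoro-2-methoxybenzene | COc1c(OCc2ccccc2)ccc(Br)c1F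
F10 | step 6 | 1-(benzyloxy)-4-(1-ethoxyvinyl)-3-fluoro-2-methoxybenzene | CCOC(=C)c1ccc(OCc2ccccc2)c(OC)c1F
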